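(All runs are simulated with constants of no real substance, and the scatter is random.)

Late readings of larch stand level with its early ones within the scatter: E reads 22% at 1.67 d and 22% at 10.0 d.

| setting | larch | cedar | elm | flask |
|---|---|---|---|---|
| E | 0.050 M | 0.050 M | 0.075 M | 0.050 M |
| Q | 0.050 M | 0.050 M | 0.075 M | 0.050 M |
| D | 0.062 M | 0.25 M | 0.125 M | 0.125 M |
| remark | run made earlier | run made earlier | run made earlier |  |
| time |  |  |  | 15 d |

- larch (time / d: E / %, Z / %): 1.67: 22, 35; 4.00: 22, 35; 5.00: 22, 37; 8.00: 24, 35; 10.0: 22, 38
- cedar (time / d: E / %, Z / %): 1.67: 2, 58; 4.00: 0, 61; 5.00: 1, 61; 8.00: 0, 59; 10.0: 3, 59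
- elm (time / d: E / %, Z / %): 1.67: 12, 49; 4.00: 9, 50; 5.00: 10, 50; 8.00: 12, 47; 10.0: 10, 48

(readings scatter by 1.5 percentage points)

- D is single-handed; E and Q are mirror images of each other, charged as a racemate, each of them at the stated concentration
- on the list of suspects stand: D + E -> Z; D + Q -> X; E <-> Q; D -> L
- the reaction counts as stopped when no species that holds the E and Q together changes by six tenths of a point or more over the second half of the time
- the handed part of D does not stay in what it makes, so the products of the two hands are mirror images too

- which holds at 15 d: what has brought the reaction to rest, or that it has not come to rest (it is still moving / D has run out first / forward and back rates have come level)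
- share of the E and Q together used up at 15 d
- Z at 15 d, in percent of the E and Q together charged
- X at 15 d, in percent of the E and Q together charged

Write S for E and Q together and f for the share of S left. In larch, E plus Z reach 60.0%, above the 50.0% charged as E, so Q feeds E, and E and Q are taken as equal. The means of the readings then give f as 44.8% in larch and 21.2% in elm. Larch used 0.0552 M of S against 0.062 M of D, and the gap is read as D lost to L.

D goes to L in proportion to D and consumes S in proportion to D times S, so D cancels and L equals a times the logarithm of S charged over S left, where a is the D lost to L per unit of that logarithm. Larch reads 0.00847 M and elm 0.00438 M, so a is taken as the mean of these readings, 0.00643 M, the leak constant.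

The flask charges D in excess of S by 0.0250 M. With no leak, f is zero. If the leak took just that excess, f would be 2.04%. The balance adds the small correction, S charged times f, to the excess, so f lies below that value. Putting the correction in gives a floor of 1.49%. This reckoning therefore has D as the limiting reagent and conversion near 98.2%.

The forecast says D has run out first, conversion 99%, Z 61% and X 38%, and of the gap in D it says: “that shortfall is the leak to L”. Its conversion stands above this reckoning's top of 98.5%.

The flask gives: D has run out first, with 0.18% of its D left at 15.0 d, conversion 98.2%, Z 62.7% and X 35.5%.

    D + E → Z (k = 0.0330 M⁻¹ min⁻¹)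
    D + Q → X (k = 0.0160 M⁻¹ min⁻¹)
    E ⇌ Q (k = 0.00230 min⁻¹)
    D → L (k = 1.60 × 10⁻⁴ min⁻¹)

The constant of D to L over the mean of the constants making Z and X is 0.00653 M, a ratio of the leak to the use of S. With the flask's conversion of 98.2%, the carried a gives L of 0.0258 M, and the flask holds 0.0266 M at 15.0 d. A neighbour flask with 0.031 M of D stands at conversion 28.8%, where the carried a gives L of 0.00218 M, and that flask holds 0.00223 M.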